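At 10.0 min the zeta run of substrate with coupling partner reads substrate at 59.7%, and at 80.0 min it reads 59.8%.

| flask | substrate | coupling partner | remark | time |
|---|---|---|---|---|
| zeta | 27 mM | 13 mM | run made earlier |  |
| theta | 27 mM | 19 mM | run made earlier |  |
| gamma | 54 mM | 25.6 mM | run made earlier |  |
| flask | 27 mM | 25.6 mM |  | 1.5 h |

| run | time / min | substrate / % | single product / % |
|---|---|---|---|
| zeta | 10.0 | 59.7 | 19.7 |
| zeta | 25.0 | 59.6 | 19.7 |
| zeta | 50.0 | 59.7 | 19.9 |
| zeta | 80.0 | 59.8 | 19.3 |
| theta | 20.0 | 47.2 | 21.0 |
| theta | 40.0 | 47.4 | 21.1 |
| theta | 50.0 | 47.2 | 21.3 |
| theta | 80.0 | 46.8 | 21.1 |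
| gamma | 20.0 | 60.3 | 19.7 |
| gamma | 40.0 | 60.3 | 19.4 |
| gamma | 50.0 | 60.1 | 19.4 |
| gamma | 80.0 | 60.2 | 19.5 |

(readings scatter by 0.3 percentage points)

- percent here means substrate units held: one side product counts as two
- the earlier runs were read with a standard deviation of 0.3 percentage points
- steps under discussion: substrate + coupling partner -> single product; coupling partner + single product -> bis adduct; coupling partner + bis adduct -> tris adduct; tris adduct -> over-reaction product; substrate + bis adduct -> side product

- how much substrate there is at 1.5 h, in percent of the substrate charged
- how much single product there is at 1.5 h, in percent of the substrate charged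
- how much bis adduct there is at 1.5 h, in percent of the substrate charged
- how much tris adduct there is at 1.5 h, in percent of the substrate charged

Does time matter in the asked flask? Its 1.5 h is 9.00 times that first zeta reading, and the theta and gamma runs are just as flat within the scatter of 0.3 percentage points. The asked flask is therefore reckoned here as a stopped flask, with the coupling partner taken as the limiting reagent.

Which setting places the stop? Gamma charges twice zeta's substrate and twice its coupling partner, so its charge ratio, coupling partner over substrate, is 0.474 against zeta's 0.481. At 50.0 min its substrate reads 60.1% against zeta's 59.7%, so the reckoning here goes by the charge ratio, which is 0.948 in the asked flask.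

What does the coupling partner cost? Call the toll the fraction of substrate lost divided by the charge ratio. Read at 50.0 min, it is 0.837 in zeta, and at theta's ratio of 0.704 it is 0.750, less than in zeta. The fall of the toll per unit of charge ratio is therefore 0.390. Taken as a straight line, it gives the asked flask a toll of 0.655, which leaves substrate at 37.9%.

The forecast gives substrate 32%, which is lower than the figure reckoned here, single product 20.5%, bis adduct 0.3% and tris adduct 11%, adding that “The runs cannot separate tris from over-reaction product”.

The flask gives substrate 36.1%, single product 20.6%, bis adduct 0% and tris adduct 0%.

    substrate + coupling partner → single product (k = 0.720 /M/s)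
    coupling partner + single product → bis adduct (k = 1.80 /M/s)
    coupling partner + bis adduct → tris adduct (k = 3.40 /M/s)
    tris adduct → over-reaction product (k = 0.00450 /s)
    substrate + bis adduct → side product (k = 0.640 /M/s)

The forecast and the asked flask part at the tris adduct, which stands in that flask at 1.73% after 0.150 h and 0% after 1.50 h, while over-reaction product reaches 15.4%. The neighbouring flask, the same charge but with 6.4 mM of coupling partner, has a charge ratio of 0.237, so the fall, counted from zeta, gives it a toll of 0.932 and leaves substrate reckoned at 77.9%. That neighbouring flask holds substrate at 77.8%.

All runs are simulated with constants of no real substance; the scatter is artificial.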